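## Structural features

The target is a 3,3''-biflavanone: two 2-aryl-2,3-dihydro-4H-chromen-4-one units (ring A = 5,7-dihydroxybenzo ring, ring C = pyranone, ring B = 2-aryl group) joined only by the C3–C3'' single bond. Atoms of the unit with the 4-methoxyphenyl ring B are unprimed; those of the unit with the 4-hydroxyphenyl ring B are double-primed. C2, C3, C3'' and C2'' are four contiguous stereocentres, (2S,3S,3''S,2''R): the unprimed unit is 2,3-cis, the double-primed unit is 2,3-trans, and C3/C3'' have like descriptors. C3 and C3'' are α to ketones and epimerisable, and the C2–O1 and C2''–O1'' bonds are benzylic aryl ethers β to a carbonyl, which open by retro-oxa-Michael reaction under base and ionise under acid. The 2,3-cis unit is the less stable arrangement, so it has to be set under kinetic control and carried on without equilibration. The halves differ only in OMe versus OH on ring B and in the configuration at C2, so a symmetric dimerisation cannot give the compound. The real difficulty is the C3–C3'' bond between two carbons of like (enolate) polarity together with a unit-specific cis/trans pattern in one stereotetrad. The key step exploits the chain C2–C3–C3''–C2'' seen without the rings A: it is a 1,4-diaryl-butane-1,4-diol whose C3 and C3'' carry the one-carbon branches C4 and C4''. Each O–C2–C3–C4 array is then that of a homoallylic alcohol (C4 as an alkene carbon), syn in the unprimed unit and anti in the double-primed unit. This is the pattern that [2,3]-Wittig rearrangement of a Z and an E allyl benzyl ether delivers, and C3–C3'' becomes the central single bond of a conjugated diene.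

## Logic of the disconnections

21 from 20. Cut: the five O–CH2Ph bonds. Reason: all phenols carry one group that leaves under neutral conditions, so the fragile 2,3-cis unit meets neither acid nor base at the end. Gain: none in skeleton, full protection of five acidic sites. Demand: the benzylic C2–O1 and C2''–O1'' bonds must survive hydrogenolysis.

20 from 18 (through 19). Cut: C4–C4a and C4''–C4a'', the two aryl–acyl bonds of rings C. Reason: each ring A is a symmetric, very electron-rich aryl ether, and closing ring C at carbon leaves the C2–O1 bonds untouched, so cis/trans is already written in the open chain (syn C2/C3 gives cis, anti C2''/C3'' gives trans). Gain: both heterocycles disappear and an acyclic 2,3-disubstituted succinic acid remains. Demand: acylation mild enough that the benzylic aryl ethers do not ionise.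

18 from 17, and 17 from 15 (through 16). Cut (as a change of functional group): the C4 and C4'' carboxyl carbons are traced to the CH= carbons of two propenyl groups. Reason: alkenes are inert placeholders for the acyl carbons through all base-mediated steps. Gain: no carbonyl group and no enolisable centre before this point. Demand: cleavage of two alkenes without oxidation of the trioxygenated rings A and without epimerisation of the α-branched dialdehyde 17.

15 from 13 and 14. Cut: O1–C8a and O1''–C8a''. Reason: forming the aryl–oxygen bond keeps the carbinol C–O bond and hence the configuration at C2 and C2''. Gain: both rings A come from one commercial aryl bromide. Demand: C–O coupling at two hindered secondary benzylic alcohols without β-hydride loss.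

13 from 10 (through 11 or 12). Cut: C2–C3 and C2''–C3''; each oxygen is reconnected to the far allylic carbon. Reason: each half is the retron of a [2,3]-Wittig rearrangement. Gain: four contiguous stereocentres reduce to two carbinol centres and two alkene geometries; the unsymmetrical pairing of ring B groups reduces to which benzyl ether sits on which end. Demand: lithiation only at the two ether CH2 groups, suprafacial chirality transfer in both halves, syn selection in the Z half and anti selection in the E half.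

10 from 9, and 9 from 3 and 8. Cut: the central C–C bond of the diene, which is the C3–C3'' bond of 21, made as an sp–sp2 bond. Reason: the bond between two carbons of like polarity is formed by cross-coupling before either carbon is a stereocentre or α to a carbonyl group. Gain: two four-carbon fragments of opposite carbinol configuration. Demand: E geometry from 8 and Z geometry from semihydrogenation of the alkyne.

8 from 6 (through 7), 6 from 4 and 5, and 3 from 1 and 2. Cut: the vinyl C–I bond and the two benzylic C–O bonds. Reason: both enantiomers of the alkynol are commercial and carry the only stereochemical information the route needs. Gain: four commercial starting materials. Demand: etherification without touching the carbinol C–O bond.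

## Other disconnections considered

Alternative 1: the disconnection that comes to mind first is the C3–C3'' bond itself, made by oxidative coupling of two flavanone enol derivatives. The forward key step would be oxidation of the silicon-tethered bis-enol ether A1 with (NH4)2Ce(NO3)6. Each new bond must form anti to the aryl group on the neighbouring C2, so both units would emerge 2,3-trans and the product would be A2, the C3 epimer of 20. The 2,3-cis unit would then require an uphill epimerisation, and flavanone enolates are prone to E1cB opening of ring C, which endangers C2. The chosen plan avoids enolate chemistry at C3 and encodes cis and trans separately in two alkene geometries.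

Alternative 2: cut the C–H bonds at C2, C3, C2'' and C3'', which leads back to the 3,3''-biflavone A3 (from an Ullmann-type union of two 3-iodoflavones). The forward key step is a twofold catalyst-controlled hydrogenation. Syn addition of hydrogen makes both units 2,3-cis and would give A4, the C2'' epimer of 21; a trans unit cannot be assigned to one half only. In addition the two tetrasubstituted, doubly ortho-flanked alkenes are poor hydrogenation substrates, and the mixed Ullmann coupling of two near-identical halides is statistical.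

Alternative 3: cut C2–C3, C2''–C3'' and both O1–C2 bonds, which leads to the 1,4-diketone A5 and two aldehydes. The forward key step is a twofold aldol condensation to the bis(arylidene) diketone A6 followed by twofold oxa-Michael closure. The symmetric A5 cannot distinguish the two aldehydes, so the mixed product forms statistically. All four stereocentres would be set by reversible conjugate addition and enol protonation, which favours 2,3-trans in both units and gives no absolute control. The chosen plan is no longer and fixes every centre by a stereospecific event.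

Key step: step 6

Remark: salts of numbered compounds, catalytic-cycle species and the partly converted species of operations that act on several like groups are not numbered, except in the key step.

## Route

Step 1
Reactants: 1 (2R)-but-3-yn-2-ol; 2 4-methoxybenzyl chloride
Product: 3 1-({[(2R)-but-3-yn-2-yl]oxy}methyl)-4-methoxybenzene
Conditions: NaH, Bu4NI (cat.), THF, 0 °C to rt
Reagents that add atoms: none
Why: Williamson ether synthesis; the sodium alkoxide of 1 displaces chloride from the benzylic halide, and the carbinol C–O bond is not broken, so the (R) centre is carried over unchanged.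

Step 2
Reactants: 4 (2S)-but-3-yn-2-ol; 5 1-(benzyloxy)-4-(chloromethyl)benzene
Product: 6 1-(benzyloxy)-4-({[(2S)-but-3-yn-2-yl]oxy}methyl)benzene
Conditions: NaH, Bu4NI (cat.), THF, 0 °C to rt
Reagents that add atoms: none
Why: Williamson ether synthesis as in step 1; the (S) centre is not involved.

Step 3
Reactants: 6 1-(benzyloxy)-4-({[(2S)-but-3-yn-2-yl]oxy}methyl)benzene
Product: 8 1-(benzyloxy)-4-({[(2S,3E)-4-iodobut-3-en-2-yl]oxy}methyl)benzene, via alkenylzirconocene chloride 7 (not isolated)
Conditions: Cp2Zr(H)Cl, CH2Cl2, rt; then I2, 0 °C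
Reagents that add atoms: iodine, [I][I]
Why: Hydrozirconation of the terminal alkyne is a syn addition that places zirconium on the terminal carbon; iodinolysis of the C–Zr bond with retention should give the E vinyl iodide, with the propargylic stereocentre untouched.

Step 4
Reactants: 3 1-({[(2R)-but-3-yn-2-yl]oxy}methyl)-4-methoxybenzene; 8 1-(benzyloxy)-4-({[(2S,3E)-4-iodobut-3-en-2-yl]oxy}methyl)benzene
Product: 9 1-(benzyloxy)-4-({[(2S,3E,7R)-7-[(4-methoxyphenyl)methoxy]oct-3-en-5-yn-2-yl]oxy}methyl)benzene
Conditions: Pd(PPh3)2Cl2 (cat.), CuI (cat.), Et3N, THF, rt, degassed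
Reagents that add atoms: none
Why: Sonogashira coupling of a vinyl iodide with a terminal alkyne proceeds with retention of the E geometry; the sp–sp2 bond formed here becomes the C3–C3'' bond of the target.

Step 5
Reactants: 9 1-(benzyloxy)-4-({[(2S,3E,7R)-7-[(4-methoxyphenyl)methoxy]oct-3-en-5-yn-2-yl]oxy}methyl)benzene
Product: 10 1-(benzyloxy)-4-({[(2S,3E,5Z,7R)-7-[(4-methoxyphenyl)methoxy]octa-3,5-dien-2-yl]oxy}methyl)benzene
Conditions: H2 (1 atm), Pd/CaCO3 poisoned with Pb(OAc)2, quinoline, EtOAc, rt, stopped after 1 equiv H2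
Reagents that add atoms: none
Why: cis-Semihydrogenation of the alkyne on poisoned palladium (Lindlar conditions) should give the Z alkene next to the existing E alkene; the poisoned catalyst does not cleave benzyl ethers.

Step 6
Reactants: 10 1-(benzyloxy)-4-({[(2S,3E,5Z,7R)-7-[(4-methoxyphenyl)methoxy]octa-3,5-dien-2-yl]oxy}methyl)benzene
Product: 13 (1S,2S,3S,4R)-4-[4-(benzyloxy)phenyl]-1-(4-methoxyphenyl)-2,3-bis[(1E)-prop-1-en-1-yl]butane-1,4-diol, via anisyl-side rearranged lithium alkoxide 11 (not isolated), via benzyloxyphenyl-side rearranged lithium alkoxide 12 (not isolated)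
Conditions: s-BuLi (4.5 equiv), THF, −78 °C (to −50 °C if needed); aq NH4Cl at −78 °C
Reagents that add atoms: none
Why: Twofold [2,3]-Wittig rearrangement, a known reaction type for benzyl ethers of secondary allylic alcohols: sec-butyllithium removes a proton from each ArCH2–O group, and each α-oxy benzylic carbanion adds suprafacially to the far alkene carbon through a five-membered envelope transition state while the allylic C–O bond breaks, so the C2–C3 and C2''–C3'' bonds form, each ether oxygen ends as the C2 or C2'' alkoxide, and no ring is closed. C3 is controlled by the (7R) carbinol centre of the Z half: allylic 1,3-strain holds its hydrogen in the alkene plane and the methyl group pseudo-equatorial, so the carbanion is delivered to the face that carries the oxygen, which should give (S) at C3 and an E propenyl group; C3'' is set in the same way by the (2S) centre of the E half. C2 follows from the Z geometry, for which the aryl group of the carbanion sits exo in the envelope and the syn (2S,3S) pair results; C2'' follows from the E geometry, which with the aryl group exo gives the anti (2''R,3''S) pair. The step needs lithiation at the two ether CH2 groups and not at the hindered tertiary dienylic C–H atoms or by addition to the diene, [2,3] shift in preference to [1,2] shift, and anti selection in the E half; low temperature and the directing ether oxygens serve the first two, and anti selection in the E half is the least secure element. The CH2 of the phenolic benzyl ether may be lithiated by the excess base, but it does not rearrange at −78 °C and is reprotonated on quench. The alkoxide formed first deactivates its own α-C–H, so the second rearrangement, through 11 or 12 in either order, is not disturbed by the first. The gain is that four contiguous stereocentres and the unsymmetrical pairing of the two halves are read off from two commercial carbinol configurations and two alkene geometries.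

Step 7
Reactants: 13 (1S,2S,3S,4R)-4-[4-(benzyloxy)phenyl]-1-(4-methoxyphenyl)-2,3-bis[(1E)-prop-1-en-1-yl]butane-1,4-diol; 14 1,3-bis(benzyloxy)-5-bromobenzene
Product: 15 1,1'-{[(1S,2S,3S,4R)-4-[4-(benzyloxy)phenyl]-1-(4-methoxyphenyl)-2,3-bis[(1E)-prop-1-en-1-yl]butane-1,4-diyl]bis(oxy)}bis[3,5-bis(benzyloxy)benzene]
Conditions: CuI (20 mol %), 3,4,7,8-tetramethyl-1,10-phenanthroline (40 mol %), Cs2CO3, 14 (4 equiv), toluene, 110 °C
Reagents that add atoms: none
Why: Ullmann-type copper-catalysed C–O coupling of secondary alcohols with an aryl bromide; the carbinol C–O bonds are not broken, so C2 and C2'' keep their configuration, and copper alkoxides are less prone to β-hydride loss than palladium alkoxides. The 1,5-diene should be stable to Cope rearrangement at this temperature.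

Step 8
Reactants: 15 1,1'-{[(1S,2S,3S,4R)-4-[4-(benzyloxy)phenyl]-1-(4-methoxyphenyl)-2,3-bis[(1E)-prop-1-en-1-yl]butane-1,4-diyl]bis(oxy)}bis[3,5-bis(benzyloxy)benzene]
Product: 17 (2S,3S)-2-[(S)-[3,5-bis(benzyloxy)phenoxy](4-methoxyphenyl)methyl]-3-[(R)-[4-(benzyloxy)phenyl][3,5-bis(benzyloxy)phenoxy]methyl]butanedial, via tetraol 16 (not isolated)
Conditions: OsO4 (cat.), NaIO4, 2,6-lutidine, 1,4-dioxane/H2O, rt; crude product used at once
Reagents that add atoms: OsO4 (catalytic oxygen carrier), O=[Os](=O)(=O)=O; NaIO4 (stoichiometric source of the two aldehyde oxygens), [Na+].[O-]I(=O)(=O)=O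
Why: Lemieux–Johnson oxidation: dihydroxylation of both propenyl groups and periodate cleavage of the diols turn the CH= carbons into the C4 and C4'' aldehydes. This reagent pair is chosen over ozone because it leaves the trioxygenated rings A alone, and the hindered weak base limits epimerisation and β-elimination of aryloxide.

Step 9
Reactants: 17 (2S,3S)-2-[(S)-[3,5-bis(benzyloxy)phenoxy](4-methoxyphenyl)methyl]-3-[(R)-[4-(benzyloxy)phenyl][3,5-bis(benzyloxy)phenoxy]methyl]butanedial
Product: 18 (2S,3S)-2-[(S)-[3,5-bis(benzyloxy)phenoxy](4-methoxyphenyl)methyl]-3-[(R)-[4-(benzyloxy)phenyl][3,5-bis(benzyloxy)phenoxy]methyl]butanedioic acid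
Conditions: NaClO2, NaH2PO4, 2-methylbut-2-ene (large excess), t-BuOH/H2O, 0 °C to rt
Reagents that add atoms: NaClO2, [Na+].[O-]Cl=O
Why: Pinnick oxidation converts α-branched aldehydes to acids without epimerisation; the alkene scavenger removes hypochlorous acid before it can chlorinate the electron-rich rings.

Step 10
Reactants: 18 (2S,3S)-2-[(S)-[3,5-bis(benzyloxy)phenoxy](4-methoxyphenyl)methyl]-3-[(R)-[4-(benzyloxy)phenyl][3,5-bis(benzyloxy)phenoxy]methyl]butanedioic acid
Product: 20 (2S,3S)-5,7-bis(benzyloxy)-3-[(2R,3S)-5,7-bis(benzyloxy)-2-[4-(benzyloxy)phenyl]-4-oxo-3,4-dihydro-2H-chromen-3-yl]-2-(4-methoxyphenyl)-2,3-dihydro-4H-chromen-4-one, via cyclic anhydride 19 (not isolated)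
Conditions: (CF3CO)2O, CH2Cl2, 0 °C to rt
Reagents that add atoms: none
Why: Twofold intramolecular Friedel–Crafts acylation: the anhydride reagent turns 18 into the trans succinic anhydride 19 and then into mixed anhydrides, and each acyl carbon attacks the position ortho to the ether oxygen of its own 3,5-bis(benzyloxy)phenoxy ring (both ortho positions are equivalent) to close a six-membered ring C. The C2–O1 and C2''–O1'' bonds are not touched, so the syn pair becomes the 2,3-cis unit and the anti pair the 2,3-trans unit; the rings B are not activated at the positions that could compete.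

Step 11
Reactants: 20 (2S,3S)-5,7-bis(benzyloxy)-3-[(2R,3S)-5,7-bis(benzyloxy)-2-[4-(benzyloxy)phenyl]-4-oxo-3,4-dihydro-2H-chromen-3-yl]-2-(4-methoxyphenyl)-2,3-dihydro-4H-chromen-4-one
Product: 21 (2S,3S)-5,7-dihydroxy-3-[(2R,3S)-5,7-dihydroxy-2-(4-hydroxyphenyl)-4-oxo-3,4-dihydro-2H-chromen-3-yl]-2-(4-methoxyphenyl)-2,3-dihydro-4H-chromen-4-one
Conditions: H2 (1 atm), Pd/C, EtOAc/MeOH, rt
Reagents that add atoms: none
Why: Hydrogenolysis of the five benzyl ethers under neutral conditions; flavanone C2–O1 bonds and the aryl ketones normally survive these conditions, and no acid or base is present that could epimerise C3 or open ring C of the cis unit.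

## Compound list

1 | (2R)-but-3-yn-2-ol | C[C@@H](O)C#C | starting material
2 | 4-methoxybenzyl chloride | COc1ccc(CCl)cc1 | starting material
3 | 1-({[(2R)-but-3-yn-2-yl]oxy}methyl)-4-methoxybenzene | COc1ccc(CO[C@H](C)C#C)cc1 | intermediate
4 | (2S)-but-3-yn-2-ol | C[C@H](O)C#C | starting material
5 | 1-(benzyloxy)-4-(chloromethyl)benzene | ClCc1ccc(OCc2ccccc2)cc1 | starting material
6 | 1-(benzyloxy)-4-({[(2S)-but-3-yn-2-yl]oxy}methyl)benzene | C#C[C@H](C)OCc1ccc(OCc2ccccc2)cc1 | intermediate
7 | chlorobis(cyclopentadienyl)[(1E,3S)-3-{[4-(benzyloxy)phenyl]methoxy}but-1-en-1-yl]zirconium (cyclopentadienyl rings drawn σ-bonded) | C[C@H](OCc1ccc(OCc2ccccc2)cc1)/C=C/[Zr](Cl)(C1C=CC=C1)C1C=CC=C1 | intermediate (not isolated)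
8 | 1-(benzyloxy)-4-({[(2S,3E)-4-iodobut-3-en-2-yl]oxy}methyl)benzene | C[C@H](OCc1ccc(OCc2ccccc2)cc1)/C=C/I | intermediate
9 | 1-(benzyloxy)-4-({[(2S,3E,7R)-7-[(4-methoxyphenyl)methoxy]oct-3-en-5-yn-2-yl]oxy}methyl)benzene | COc1ccc(CO[C@H](C)C#C/C=C/[C@H](C)OCc2ccc(OCc3ccccc3)cc2)cc1 | intermediate
10 | 1-(benzyloxy)-4-({[(2S,3E,5Z,7R)-7-[(4-methoxyphenyl)methoxy]octa-3,5-dien-2-yl]oxy}methyl)benzene | COc1ccc(CO[C@H](C)/C=C\C=C\[C@H](C)OCc2ccc(OCc3ccccc3)cc2)cc1 | intermediate
11 | lithium (1S,2S,3E,5S)-5-{[4-(benzyloxy)phenyl]methoxy}-1-(4-methoxyphenyl)-2-[(1E)-prop-1-en-1-yl]hex-3-en-1-olate | COc1ccc(cc1)[C@@H]([O-])[C@@H](/C=C/C)/C=C/[C@H](C)OCc1ccc(OCc2ccccc2)cc1.[Li+] | intermediate (not isolated)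
12 | lithium (1R,2S,3Z,5R)-1-[4-(benzyloxy)phenyl]-5-[(4-methoxyphenyl)methoxy]-2-[(1E)-prop-1-en-1-yl]hex-3-en-1-olate | COc1ccc(CO[C@H](C)/C=C\[C@H](/C=C/C)[C@@H]([O-])c2ccc(OCc3ccccc3)cc2)cc1.[Li+] | intermediate (not isolated)
13 | (1S,2S,3S,4R)-4-[4-(benzyloxy)phenyl]-1-(4-methoxyphenyl)-2,3-bis[(1E)-prop-1-en-1-yl]butane-1,4-diol | COc1ccc(cc1)[C@@H](O)[C@@H](/C=C/C)[C@H](/C=C/C)[C@@H](O)c1ccc(OCc2ccccc2)cc1 | intermediate
14 | 1,3-bis(benzyloxy)-5-bromobenzene | Brc1cc(OCc2ccccc2)cc(OCc2ccccc2)c1 | starting material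
15 | 1,1'-{[(1S,2S,3S,4R)-4-[4-(benzyloxy)phenyl]-1-(4-methoxyphenyl)-2,3-bis[(1E)-prop-1-en-1-yl]butane-1,4-diyl]bis(oxy)}bis[3,5-bis(benzyloxy)benzene] | COc1ccc(cc1)[C@@H](Oc1cc(OCc2ccccc2)cc(OCc2ccccc2)c1)[C@@H](/C=C/C)[C@H](/C=C/C)[C@@H](Oc1cc(OCc2ccccc2)cc(OCc2ccccc2)c1)c1ccc(OCc2ccccc2)cc1 | intermediate
16 | tetraol of 15 in which both propenyl groups are 1,2-dihydroxypropyl groups (new carbinol centres unassigned, other centres as in 15) | COc1ccc(cc1)[C@@H](Oc1cc(OCc2ccccc2)cc(OCc2ccccc2)c1)[C@@H](C(O)C(C)O)[C@H](C(O)C(C)O)[C@@H](Oc1cc(OCc2ccccc2)cc(OCc2ccccc2)c1)c1ccc(OCc2ccccc2)cc1 | intermediate (not isolated)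
17 | (2S,3S)-2-[(S)-[3,5-bis(benzyloxy)phenoxy](4-methoxyphenyl)methyl]-3-[(R)-[4-(benzyloxy)phenyl][3,5-bis(benzyloxy)phenoxy]methyl]butanedial | COc1ccc(cc1)[C@@H](Oc1cc(OCc2ccccc2)cc(OCc2ccccc2)c1)[C@@H](C=O)[C@H](C=O)[C@@H](Oc1cc(OCc2ccccc2)cc(OCc2ccccc2)c1)c1ccc(OCc2ccccc2)cc1 | intermediate
18 | (2S,3S)-2-[(S)-[3,5-bis(benzyloxy)phenoxy](4-methoxyphenyl)methyl]-3-[(R)-[4-(benzyloxy)phenyl][3,5-bis(benzyloxy)phenoxy]methyl]butanedioic acid | COc1ccc(cc1)[C@@H](Oc1cc(OCc2ccccc2)cc(OCc2ccccc2)c1)[C@@H](C(O)=O)[C@H](C(O)=O)[C@@H](Oc1cc(OCc2ccccc2)cc(OCc2ccccc2)c1)c1ccc(OCc2ccccc2)cc1 | intermediate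
19 | (3S,4S)-3-[(S)-[3,5-bis(benzyloxy)phenoxy](4-methoxyphenyl)methyl]-4-[(R)-[4-(benzyloxy)phenyl][3,5-bis(benzyloxy)phenoxy]methyl]oxolane-2,5-dione | COc1ccc(cc1)[C@@H](Oc1cc(OCc2ccccc2)cc(OCc2ccccc2)c1)[C@H]1C(=O)OC(=O)[C@@H]1[C@@H](Oc1cc(OCc2ccccc2)cc(OCc2ccccc2)c1)c1ccc(OCc2ccccc2)cc1 | intermediate (not isolated)
20 | (2S,3S)-5,7-bis(benzyloxy)-3-[(2R,3S)-5,7-bis(benzyloxy)-2-[4-(benzyloxy)phenyl]-4-oxo-3,4-dihydro-2H-chromen-3-yl]-2-(4-methoxyphenyl)-2,3-dihydro-4H-chromen-4-one | COc1ccc([C@H]2Oc3cc(OCc4ccccc4)cc(OCc4ccccc4)c3C(=O)[C@H]2[C@@H]2C(=O)c3c(OCc4ccccc4)cc(OCc4ccccc4)cc3O[C@H]2c2ccc(OCc3ccccc3)cc2)cc1 | intermediate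
21 | (2S,3S)-5,7-dihydroxy-3-[(2R,3S)-5,7-dihydroxy-2-(4-hydroxyphenyl)-4-oxo-3,4-dihydro-2H-chromen-3-yl]-2-(4-methoxyphenyl)-2,3-dihydro-4H-chromen-4-one | COc1ccc([C@H]2Oc3cc(O)cc(O)c3C(=O)[C@H]2[C@@H]2C(=O)c3c(O)cc(O)cc3O[C@H]2c2ccc(O)cc2)cc1 | target

## Step count and least certain steps

Total step count: 11. Longest linear sequence: 10 steps (from 4 through 6, 8, 9, 10, 13, 15, 17, 18 and 20 to 21). The least certain steps are step 6 (key step), step 7 and step 10.

Step 6 (key step). What may go wrong: lithiation at sites other than the two ether CH2 groups (the tertiary dienylic C–H next to each ether oxygen, addition of the alkyllithium to the diene), incomplete anti selection in the E half because aryl-stabilised carbanions discriminate less well there than in the Z case, and [1,2]-shift if the second, more hindered rearrangement needs warming. The fallback keeps the Z-half rearrangement and sets C2''/C3'' by a catalyst-controlled allylboration. It sets out from 3 and comes back at 17.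
- Sonogashira coupling of 3 with (E)-3-iodoprop-2-en-1-ol (Pd(PPh3)2Cl2, CuI, Et3N) should give (2E,6R)-6-[(4-methoxyphenyl)methoxy]hept-2-en-4-yn-1-ol F1.
- cis-Semihydrogenation as in step 5 should give (2E,4Z,6R)-6-[(4-methoxyphenyl)methoxy]hepta-2,4-dien-1-ol F2.
- Borylation of the allylic alcohol with B2pin2 and Pd(MeCN)4(BF4)2 should give 2-[(2E,4Z,6R)-6-[(4-methoxyphenyl)methoxy]hepta-2,4-dien-1-yl]-4,4,5,5-tetramethyl-1,3,2-dioxaborolane F3.
- Addition of F3 to 4-(benzyloxy)benzaldehyde under the enantiomer of the 3,3'-bis(2,4,6-triisopropylphenyl)-BINOL phosphoric acid that delivers the (R) carbinol passes through a chair transition state at the γ-carbon. The E geometry therefore becomes the anti pair of (1R,2S,3Z,5R)-1-[4-(benzyloxy)phenyl]-2-ethenyl-5-[(4-methoxyphenyl)methoxy]hex-3-en-1-ol F4.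
- [2,3]-Wittig rearrangement of the remaining Z allyl ether of F4 (s-BuLi, 3 equiv, THF, −78 °C) should give (1S,2S,3S,4R)-4-[4-(benzyloxy)phenyl]-3-ethenyl-1-(4-methoxyphenyl)-2-[(1E)-prop-1-en-1-yl]butane-1,4-diol F5, which differs from 13 only by a vinyl in place of one propenyl group.
- Copper-catalysed arylation with 14 as in step 7 should give 1,1'-{[(1S,2S,3S,4R)-4-[4-(benzyloxy)phenyl]-3-ethenyl-1-(4-methoxyphenyl)-2-[(1E)-prop-1-en-1-yl]butane-1,4-diyl]bis(oxy)}bis[3,5-bis(benzyloxy)benzene] F6, and the oxidative cleavage of step 8 then gives 17.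

Step 7. What may go wrong: no arylation or only single arylation, because each secondary benzylic alkoxide is flanked by a branched carbon and the copper alkoxide forms slowly; on prolonged heating, loss of material by oxidation of the benzylic alkoxides. The fallback replaces the catalytic coupling by a metal-free aryl transfer from trivalent iodine at room temperature. It sets out from 13 and comes back at 15. Commercial 3,5-bis(benzyloxy)phenylboronic acid and 2,4,6-trimethyl(diacetoxyiodo)benzene with BF3·OEt2 in CH2Cl2 should give [3,5-bis(benzyloxy)phenyl](2,4,6-trimethylphenyl)iodonium tetrafluoroborate F7. The disodium alkoxide of 13 (NaH, toluene, rt) should take up the less hindered aryl group of F7 by ligand coupling, with the mesityl group as the ligand that is not transferred.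

Step 10. What may go wrong: ionisation of the benzylic C2–O and C2''–O aryl ethers by the acid set free (loss of aryloxide and capture of the cation by the neighbouring carboxyl group as a γ-lactone) before acylation, or acid-mediated loss of the cis configuration. The fallback avoids acid and reverses the order in which the two bonds of ring C are made. It sets out from 13 and comes back at 20.
- Ozonolysis of 13 (O3, CH2Cl2/MeOH, −78 °C; Me2S) should give the cis-fused bis-lactol 4-[4-(benzyloxy)phenyl]-8-(4-methoxyphenyl)-3,7-dioxabicyclo[3.3.0]octane-2,6-diol F8.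
- Oxidation (PhI(OAc)2, TEMPO) should give the bis-lactone 4-[4-(benzyloxy)phenyl]-8-(4-methoxyphenyl)-3,7-dioxabicyclo[3.3.0]octane-2,6-dione F9 (methoxyphenyl exo, benzyloxyphenyl endo), a rigid compound on which the stereotetrad can be checked.
- Separately, 5-fluorobenzene-1,3-diol with benzyl bromide and K2CO3 should give 1,3-bis(benzyloxy)-5-fluorobenzene F10, and N-bromosuccinimide should give 2-bromo-1,5-bis(benzyloxy)-3-fluorobenzene F11.
- Bromine–lithium exchange (n-BuLi, THF, −78 °C) should give [2,4-bis(benzyloxy)-6-fluorophenyl]lithium F12, which adds once to each lactone carbonyl of F9 to form the C4–C4a and C4''–C4a'' bonds in (2S,3S)-1,4-bis[2,4-bis(benzyloxy)-6-fluorophenyl]-2-[(S)-hydroxy(4-methoxyphenyl)methyl]-3-[(R)-[4-(benzyloxy)phenyl](hydroxy)methyl]butane-1,4-dione F13.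
- KN(SiMe3)2 (2 equiv, THF, −78 to 0 °C) should then close both O1–C8a bonds by intramolecular SNAr displacement of the fluorides ortho to the ketones, with retention at C2 and C2'', to give 20.

## Further compounds

F1 | step 6 | (2E,6R)-6-[(4-methoxyphenyl)methoxy]hept-2-en-4-yn-1-ol | COc1ccc(CO[C@H](C)C#C/C=C/CO)cc1
F2 | step 6 | (2E,4Z,6R)-6-[(4-methoxyphenyl)methoxy]hepta-2,4-dien-1-ol | COc1ccc(CO[C@H](C)/C=C\C=C\CO)cc1
F3 | step 6 | 2-[(2E,4Z,6R)-6-[(4-methoxyphenyl)methoxy]hepta-2,4-dien-1-yl]-4,4,5,5-tetramethyl-1,3,2-dioxaborolane | COc1ccc(CO[C@H](C)/C=C\C=C\CB2OC(C)(C)C(C)(C)O2)cc1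
F4 | step 6 | (1R,2S,3Z,5R)-1-[4-(benzyloxy)phenyl]-2-ethenyl-5-[(4-methoxyphenyl)methoxy]hex-3-en-1-ol | COc1ccc(CO[C@H](C)/C=C\[C@H](C=C)[C@@H](O)c2ccc(OCc3ccccc3)cc2)cc1
F5 | step 6 | (1S,2S,3S,4R)-4-[4-(benzyloxy)phenyl]-3-ethenyl-1-(4-methoxyphenyl)-2-[(1E)-prop-1-en-1-yl]butane-1,4-diol | COc1ccc(cc1)[C@@H](O)[C@@H](/C=C/C)[C@H](C=C)[C@@H](O)c1ccc(OCc2ccccc2)cc1
F6 | step 6 | 1,1'-{[(1S,2S,3S,4R)-4-[4-(benzyloxy)phenyl]-3-ethenyl-1-(4-methoxyphenyl)-2-[(1E)-prop-1-en-1-yl]butane-1,4-diyl]bis(oxy)}bis[3,5-bis(benzyloxy)benzene] | COc1ccc(cc1)[C@@H](Oc1cc(OCc2ccccc2)cc(OCc2ccccc2)c1)[C@@H](/C=C/C)[C@H](C=C)[C@@H](Oc1cc(OCc2ccccc2)cc(OCc2ccccc2)c1)c1ccc(OCc2ccccc2)cc1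
F7 | step 7 | [3,5-bis(benzyloxy)phenyl](2,4,6-trimethylphenyl)iodonium tetrafluoroborate | Cc1cc(C)c([I+]c2cc(OCc3ccccc3)cc(OCc3ccccc3)c2)c(C)c1.F[B-](F)(F)F
F8 | step 10 | 4-[4-(benzyloxy)phenyl]-8-(4-methoxyphenyl)-3,7-dioxabicyclo[3.3.0]octane-2,6-diol (cis-fused, lactol centres unassigned) | COc1ccc(cc1)[C@@H]1[C@@H]2[C@H](C(O)O1)[C@H](c1ccc(OCc3ccccc3)cc1)OC2O
F9 | step 10 | 4-[4-(benzyloxy)phenyl]-8-(4-methoxyphenyl)-3,7-dioxabicyclo[3.3.0]octane-2,6-dione (cis-fused, methoxyphenyl exo, benzyloxyphenyl endo) | COc1ccc(cc1)[C@@H]1[C@@H]2[C@H](C(=O)O1)[C@H](c1ccc(OCc3ccccc3)cc1)OC2=O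
F10 | step 10 | 1,3-bis(benzyloxy)-5-fluorobenzene | Fc1cc(OCc2ccccc2)cc(OCc2ccccc2)c1
F11 | step 10 | 2-bromo-1,5-bis(benzyloxy)-3-fluorobenzene | Brc1c(F)cc(OCc2ccccc2)cc1OCc1ccccc1
F12 | step 10 | [2,4-bis(benzyloxy)-6-fluorophenyl]lithium | [Li]c1c(F)cc(OCc2ccccc2)cc1OCc1ccccc1
F13 | step 10 | (2S,3S)-1,4-bis[2,4-bis(benzyloxy)-6-fluorophenyl]-2-[(S)-hydroxy(4-methoxyphenyl)methyl]-3-[(R)-[4-(benzyloxy)phenyl](hydroxy)methyl]butane-1,4-dione | COc1ccc(cc1)[C@@H](O)[C@@H](C(=O)c1c(F)cc(OCc2ccccc2)cc1OCc1ccccc1)[C@H](C(=O)c1c(F)cc(OCc2ccccc2)cc1OCc1ccccc1)[C@@H](O)c1ccc(OCc2ccccc2)cc1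
A1 | alternative 1 | diisopropylsilanediyl bis-enol ether of (2S)-5,7-bis(benzyloxy)-2-(4-methoxyphenyl)chroman-4-one and (2R)-5,7-bis(benzyloxy)-2-[4-(benzyloxy)phenyl]chroman-4-one | COc1ccc(cc1)[C@@H]1C=C(O[Si](C(C)C)(C(C)C)OC2=C[C@@H](Oc3cc(OCc4ccccc4)cc(OCc4ccccc4)c23)c2ccc(OCc3ccccc3)cc2)c2c(OCc3ccccc3)cc(OCc3ccccc3)cc2O1
A2 | alternative 1 | (2S,3R)-5,7-bis(benzyloxy)-3-[(2R,3S)-5,7-bis(benzyloxy)-2-[4-(benzyloxy)phenyl]-4-oxo-3,4-dihydro-2H-chromen-3-yl]-2-(4-methoxyphenyl)-2,3-dihydro-4H-chromen-4-one (C3 epimer of 20, both units 2,3-trans) | COc1ccc([C@H]2Oc3cc(OCc4ccccc4)cc(OCc4ccccc4)c3C(=O)[C@@H]2[C@@H]2C(=O)c3c(OCc4ccccc4)cc(OCc4ccccc4)cc3O[C@H]2c2ccc(OCc3ccccc3)cc2)cc1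
A3 | alternative 2 | 5,7-bis(benzyloxy)-3-{5,7-bis(benzyloxy)-2-[4-(benzyloxy)phenyl]-4-oxo-4H-chromen-3-yl}-2-(4-methoxyphenyl)-4H-chromen-4-one | COc1ccc(cc1)C1=C(C(=O)c2c(OCc3ccccc3)cc(OCc3ccccc3)cc2O1)C1=C(Oc2cc(OCc3ccccc3)cc(OCc3ccccc3)c2C1=O)c1ccc(OCc2ccccc2)cc1
A4 | alternative 2 | (2S,3S)-5,7-dihydroxy-3-[(2S,3S)-5,7-dihydroxy-2-(4-hydroxyphenyl)-4-oxo-3,4-dihydro-2H-chromen-3-yl]-2-(4-methoxyphenyl)-2,3-dihydro-4H-chromen-4-one (C2'' epimer of 21, both units 2,3-cis) | COc1ccc([C@H]2Oc3cc(O)cc(O)c3C(=O)[C@H]2[C@@H]2C(=O)c3c(O)cc(O)cc3O[C@@H]2c2ccc(O)cc2)cc1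
A5 | alternative 3 | 1,4-bis[2,4-bis(benzyloxy)-6-hydroxyphenyl]butane-1,4-dione | O=C(CCC(=O)c1c(O)cc(OCc2ccccc2)cc1OCc1ccccc1)c1c(O)cc(OCc2ccccc2)cc1OCc1ccccc1
A6 | alternative 3 | (2E,3E)-2-[4-(benzyloxy)benzylidene]-1,4-bis[2,4-bis(benzyloxy)-6-hydroxyphenyl]-3-(4-methoxybenzylidene)butane-1,4-dione | COc1ccc(/C=C(/C(=O)c2c(O)cc(OCc3ccccc3)cc2OCc2ccccc2)\C(=C/c2ccc(OCc3ccccc3)cc2)C(=O)c2c(O)cc(OCc3ccccc3)cc2OCc2ccccc2)cc1
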